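**Plan**

1. Atoms are numbered C1 (alkyne CH) to C15 (ethyl CH3); the oxocane is O–C6–C7–C8–C9–C10–C11–C12.
2. Retrosynthetic cuts, in order: the two acetates and the acetonide-masked 9,10-diol; C3=C4 (Z-enyne from a C4 aldehyde); C7–O and C6–H (hydroboration of a C6=C7 enol ether, then inversion); C5–C6 (Negishi coupling on the ketene acetal phosphate of a C6 lactone).
3. Enabling feature: C6 (on the ring oxygen) and oxygenated C10 face each other across the eight-membered ring. A C6=C10 bond therefore turns it into a 2-oxabicyclo[3.3.0]oct-1(5)-ene, a dihydrofuran (O, C6, C10, C11, C12) fused to a cyclopentene (C6–C10); cleaving that alkene returns the oxocane as a C6 lactone and C10 ketone.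
4. Forward: cyclopentane-1,3-dione (C6–C10) is C-alkylated at C10 by a C11–C15 epoxide and closed to the bicyclic vinylogous ester; C9 is reduced and silylated; ozonolysis opens the bicycle; then C10 reduction, C5–C6 coupling, C7 oxygenation, enyne and acetates.
5. Stereochemistry: C12/C13 from a Sharpless kinetic resolution; C9 from an oxazaborolidine-catalysed reduction; C10 from C9; C6 from hydroboration anti to the C12 side chain; C7 by hydroboration then Mitsunobu inversion; the Z-alkene from a Peterson olefination.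

Key step: step 6

Remark (assumption): (1,3-dioxolan-2-ylmethyl)zinc bromide (THF solution) and 1,3-bis(triisopropylsilyl)propyne are taken as purchased reagents.

**Route**

Step 1
Reactants: 1 (±)-pent-1-en-3-ol
Product: 2 (2R,3S)-1,2-epoxypentan-3-ol
Conditions: Ti(OiPr)4 (10 mol %), L-(+)-diisopropyl tartrate (15 mol %), t-BuOOH (0.45 equiv), 4 Å molecular sieves, CH2Cl2, −20 °C; non-aqueous work-up, distillation
Reagents that add atoms: tert-butyl hydroperoxide, CC(C)(C)OO
Why: Sharpless asymmetric epoxidation used as a kinetic resolution: with L-(+)-tartrate the (S)-enantiomer of 1 should be epoxidised much faster than the (R)-enantiomer and from the face that gives the erythro product, which sets C13 (S) and C12 (R), while unreacted (R)-1 is removed by distillation.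

Step 2
Reactants: 2 (2R,3S)-1,2-epoxypentan-3-ol
Product: 3 tert-butyldimethyl{(1S)-1-[(2R)-oxiran-2-yl]propoxy}silane
Conditions: TBSCl, imidazole, DMF, 0 °C → rt
Reagents that add atoms: tert-butyldimethylsilyl chloride, CC(C)(C)[Si](C)(C)Cl
Why: Routine silylation of the secondary alcohol under weakly basic conditions that leave the epoxide intact; the TBS ether masks O13 so that only O12 can later close the furan ring.

Step 3
Reactants: 3 tert-butyldimethyl{(1S)-1-[(2R)-oxiran-2-yl]propoxy}silane; 4 cyclopentane-1,3-dione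
Product: 6 (2R)-2-[(1S)-1-(tert-butyldimethylsilyloxy)propyl]-2,3,5,6-tetrahydro-4H-cyclopenta[b]furan-4-one, via hydroxyalkyl dione 5 (not isolated)
Conditions: 4 (2 equiv), NaOH (2 equiv), EtOH–H2O (1:1), 70 °C; 1 M HCl to pH 4, extraction; then pyridinium p-toluenesulfonate (5 mol %), toluene, 80 °C, 4 Å molecular sieves
Reagents that add atoms: none
Why: Base-mediated C-alkylation of the 1,3-dione enolate by the terminal epoxide (SN2 at the unhindered C11, so C12 is retained) followed by acid cyclodehydration, in which the liberated C12 hydroxyl adds to the C6 carbonyl in a 5-exo-trig hemiketalisation and water is lost to give the vinylogous ester.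

Step 4
Reactants: 6 (2R)-2-[(1S)-1-(tert-butyldimethylsilyloxy)propyl]-2,3,5,6-tetrahydro-4H-cyclopenta[b]furan-4-one
Product: 7 (2R,4R)-2-[(1S)-1-(tert-butyldimethylsilyloxy)propyl]-3,4,5,6-tetrahydro-2H-cyclopenta[b]furan-4-ol
Conditions: (S)-1-methyl-3,3-diphenyl-tetrahydro-1H,3H-pyrrolo[1,2-c][1,3,2]oxazaborole [(S)-Me-CBS, 0.2 equiv], BH3·SMe2 (1.0 equiv), THF, −20 → 0 °C; MeOH quench, aq. NaHCO3; chromatography on Et3N-deactivated silica
Reagents that add atoms: none
Why: Corey–Bakshi–Shibata reduction: the carbonyl oxygen binds the catalyst boron anti to the larger α-branched alkenyl side (C10) and hydride is delivered from the coordinated borane, which should set C9 as R by reagent control; quench and work-up are kept basic because the enol-ether allylic alcohol ionises with acid.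

Step 5
Reactants: 7 (2R,4R)-2-[(1S)-1-(tert-butyldimethylsilyloxy)propyl]-3,4,5,6-tetrahydro-2H-cyclopenta[b]furan-4-ol
Product: 8 tert-butyldimethyl{(1S)-1-[(2R,4R)-4-(triethylsilyloxy)-3,4,5,6-tetrahydro-2H-cyclopenta[b]furan-2-yl]propoxy}silane
Conditions: Et3SiCl, imidazole, DMAP (cat.), CH2Cl2, 0 °C
Reagents that add atoms: chlorotriethylsilane, CC[Si](Cl)(CC)CC
Why: Silylation under basic conditions protects the labile allylic alcohol; the triethylsilyl group is chosen because it can later be exchanged for the acetonide without touching the TBS ether.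

Step 6
Reactants: 8 tert-butyldimethyl{(1S)-1-[(2R,4R)-4-(triethylsilyloxy)-3,4,5,6-tetrahydro-2H-cyclopenta[b]furan-2-yl]propoxy}silane
Product: 10 (5R,8R)-8-[(1S)-1-(tert-butyldimethylsilyloxy)propyl]-5-(triethylsilyloxy)oxocane-2,6-dione, via methoxy hydroperoxide 9 (not isolated)
Conditions: O3, CH2Cl2–MeOH (4:1), NaHCO3, −78 °C; N2 purge; Me2S, −78 °C → rt
Reagents that add atoms: ozone, O=[O+][O-]
Why: Ozone adds as a 1,3-dipole to the electron-rich tetrasubstituted C6=C10 enol ether, the primary ozonide cycloreverts to the C6 lactone carbonyl and a C10 carbonyl oxide, methanol traps the latter as methoxy hydroperoxide 9, and dimethyl sulfide reduces it to the C10 ketone. The closest known reaction type is the ozonolytic (Criegee) cleavage of ring-fused bicyclic enol ethers to medium-ring keto lactones. No ring is closed by bond formation: the oxocane is the periphery of the two fused five-membered rings and appears by scission of their shared C6=C10 bond, so the usual penalties of an eight-membered cyclisation are avoided. No stereocentre is created, and C9, C12 and C13 are carried through unchanged because the work-up is neutral and the α-silyloxy ketone is not exposed to base. The step needs chemoselectivity only, which is secured by the enol ether being the sole alkene and the most ozone-reactive site, while solid NaHCO3 protects the acid-labile allylic silyl ether and enol ether until cleavage is complete.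

Step 7
Reactants: 10 (5R,8R)-8-[(1S)-1-(tert-butyldimethylsilyloxy)propyl]-5-(triethylsilyloxy)oxocane-2,6-dione
Product: 11 (5R,6S,8R)-8-[(1S)-1-(tert-butyldimethylsilyloxy)propyl]-6-hydroxy-5-(triethylsilyloxy)oxocan-2-one
Conditions: LiBH(s-Bu)3 (1.1 equiv), THF, −78 °C; AcOH in THF at −78 °C, then pH 7 phosphate buffer
Reagents that add atoms: none
Why: Ketone reduction by a bulky borohydride at −78 °C, where the lactone is inert: hydride should approach C10 from the ring face opposite the adjacent C9 silyloxy group (Felkin–Anh-type attack anti to the polar substituent), which places the new hydroxyl cis to O9 (10S).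

Step 8
Reactants: 11 (5R,6S,8R)-8-[(1S)-1-(tert-butyldimethylsilyloxy)propyl]-6-hydroxy-5-(triethylsilyloxy)oxocan-2-one
Product: 12 (5R,6S,8R)-8-[(1S)-1-(tert-butyldimethylsilyloxy)propyl]-5,6-(isopropylidenedioxy)oxocan-2-one
Conditions: 2,2-dimethoxypropane (solvent), camphorsulfonic acid (10 mol %), 0 °C → rt; Et3N quench
Reagents that add atoms: 2,2-dimethoxypropane, COC(C)(C)OC
Why: Acid-catalysed transketalisation: the free C10 hydroxyl is captured as a mixed ketal whose oxocarbenium ion is closed by O9 with loss of the triethylsilyl group to methanol, giving the cis-fused dioxolane directly so that no γ-hydroxy lactone able to ring-contract accumulates; the hindered TBS ether should survive.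

Step 9
Reactants: 12 (5R,6S,8R)-8-[(1S)-1-(tert-butyldimethylsilyloxy)propyl]-5,6-(isopropylidenedioxy)oxocan-2-one
Product: 13 (5R,6S,8R)-8-[(1S)-1-(tert-butyldimethylsilyloxy)propyl]-5,6-(isopropylidenedioxy)-5,6,7,8-tetrahydro-4H-oxocin-2-yl diphenyl phosphate
Conditions: KN(SiMe3)2 (1.5 equiv), (PhO)2P(O)Cl (1.5 equiv), DMPU, THF, −78 °C
Reagents that add atoms: diphenyl phosphorochloridate, O=P(Cl)(Oc1ccccc1)Oc1ccccc1
Why: Kinetic enolisation of the lactone at C7 (the only acidic C–H) and O-phosphorylation of the potassium enolate gives the ketene acetal phosphate, the standard way of turning a lactone carbonyl into a cross-coupling site.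

Step 10
Reactants: 13 (5R,6S,8R)-8-[(1S)-1-(tert-butyldimethylsilyloxy)propyl]-5,6-(isopropylidenedioxy)-5,6,7,8-tetrahydro-4H-oxocin-2-yl diphenyl phosphate
Product: 14 2-{[(5R,6S,8R)-8-[(1S)-1-(tert-butyldimethylsilyloxy)propyl]-5,6-(isopropylidenedioxy)-5,6,7,8-tetrahydro-4H-oxocin-2-yl]methyl}-1,3-dioxolane
Conditions: (1,3-dioxolan-2-ylmethyl)zinc bromide (0.5 M in THF, 3 equiv), Pd(PPh3)4 (5 mol %), THF, 50 °C; chromatography on Et3N-deactivated silica
Reagents that add atoms: (1,3-dioxolan-2-ylmethyl)zinc bromide, Br[Zn]CC1OCCO1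
Why: Negishi coupling: zerovalent palladium inserts into the C6–O(phosphate) bond, the alkylzinc transmetalates and reductive elimination forms C5–C6, installing C4 at the aldehyde oxidation level as a dioxolane that is inert to borane.

Step 11
Reactants: 14 2-{[(5R,6S,8R)-8-[(1S)-1-(tert-butyldimethylsilyloxy)propyl]-5,6-(isopropylidenedioxy)-5,6,7,8-tetrahydro-4H-oxocin-2-yl]methyl}-1,3-dioxolane
Product: 16 (2R,3S,5R,6S,8R)-2-(1,3-dioxolan-2-ylmethyl)-8-[(1S)-1-(tert-butyldimethylsilyloxy)propyl]-5,6-(isopropylidenedioxy)oxocan-3-ol, via alkylborane 15 (not isolated)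
Conditions: BH3·THF (3 equiv), THF, 0 °C → rt; then 3 M NaOH, 30 % H2O2, 0 °C
Reagents that add atoms: hydrogen peroxide, OO
Why: Hydroboration–oxidation of the enol ether: boron adds to C7 and hydrogen to C6 in a syn fashion from the face opposite the C12 side chain (which flanks C6 across the ring oxygen), so H6 should end up cis to H12 (6R) and the C7 hydroxyl trans to the C5 substituent (7S), with retention in the peroxide oxidation.

Step 12
Reactants: 16 (2R,3S,5R,6S,8R)-2-(1,3-dioxolan-2-ylmethyl)-8-[(1S)-1-(tert-butyldimethylsilyloxy)propyl]-5,6-(isopropylidenedioxy)oxocan-3-ol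
Product: 17 (2R,3R,5R,6S,8R)-2-(1,3-dioxolan-2-ylmethyl)-8-[(1S)-1-(tert-butyldimethylsilyloxy)propyl]-5,6-(isopropylidenedioxy)oxocan-3-yl acetate
Conditions: PPh3, DIAD, AcOH, toluene, 0 °C → rt
Reagents that add atoms: acetic acid, CC(=O)O
Why: Mitsunobu reaction: the C7 alcohol is activated as its alkoxyphosphonium ion and displaced by acetate in an SN2 process with inversion, which gives the 7R acetate cis to the C6 side chain in one operation.

Step 13
Reactants: 17 (2R,3R,5R,6S,8R)-2-(1,3-dioxolan-2-ylmethyl)-8-[(1S)-1-(tert-butyldimethylsilyloxy)propyl]-5,6-(isopropylidenedioxy)oxocan-3-yl acetate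
Product: 18 (2R,3R,5R,6S,8R)-8-[(1S)-1-(tert-butyldimethylsilyloxy)propyl]-5,6-(isopropylidenedioxy)-2-(2-oxoethyl)oxocan-3-yl acetate
Conditions: pyridinium p-toluenesulfonate (0.5 equiv), acetone–H2O (10:1), 60 °C
Reagents that add atoms: water, O
Why: Acid-catalysed acetal exchange and hydrolysis frees the C4 aldehyde, and using acetone as solvent keeps the isopropylidene acetal in place by mass action while the acetate and TBS ether are stable to the weak acid.

Step 14
Reactants: 18 (2R,3R,5R,6S,8R)-8-[(1S)-1-(tert-butyldimethylsilyloxy)propyl]-5,6-(isopropylidenedioxy)-2-(2-oxoethyl)oxocan-3-yl acetate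
Product: 19 (2R,3R,5R,6S,8R)-8-[(1S)-1-(tert-butyldimethylsilyloxy)propyl]-5,6-(isopropylidenedioxy)-2-[(2Z)-5-(triisopropylsilyl)pent-2-en-4-yn-1-yl]oxocan-3-yl acetate
Conditions: 1,3-bis(triisopropylsilyl)propyne (1.3 equiv), n-BuLi (1.25 equiv), THF, −78 °C, 30 min; then 18, −78 → 0 °C; aq. NH4Cl
Reagents that add atoms: 1,3-bis(triisopropylsilyl)propyne, CC(C)[Si](C(C)C)(C(C)C)CC#C[Si](C(C)C)(C(C)C)C(C)C
Why: Peterson olefination with the lithiated 1,3-bis(silyl)propyne: addition to the aldehyde and syn elimination of silanolate should give the Z-enyne selectively because the bulky triisopropylsilyl groups control the addition geometry, and at −78 °C the aldehyde reacts far faster than the acetate.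

Step 15
Reactants: 19 (2R,3R,5R,6S,8R)-8-[(1S)-1-(tert-butyldimethylsilyloxy)propyl]-5,6-(isopropylidenedioxy)-2-[(2Z)-5-(triisopropylsilyl)pent-2-en-4-yn-1-yl]oxocan-3-yl acetate
Product: 20 (2R,3R,5R,6S,8R)-8-[(1S)-1-hydroxypropyl]-5,6-(isopropylidenedioxy)-2-[(2Z)-pent-2-en-4-yn-1-yl]oxocan-3-yl acetate
Conditions: Bu4NF (3 equiv), AcOH (3 equiv), THF, 0 °C → 40 °C
Reagents that add atoms: none
Why: Fluoride-induced desilylation removes the alkynyl silyl group and the O13 TBS ether together; buffering with acetic acid suppresses acetate cleavage or migration, and the acetonide is inert.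

Step 16
Reactants: 20 (2R,3R,5R,6S,8R)-8-[(1S)-1-hydroxypropyl]-5,6-(isopropylidenedioxy)-2-[(2Z)-pent-2-en-4-yn-1-yl]oxocan-3-yl acetate
Product: 21 (2R,3R,5R,6S,8R)-8-[(1S)-1-acetoxypropyl]-5,6-(isopropylidenedioxy)-2-[(2Z)-pent-2-en-4-yn-1-yl]oxocan-3-yl acetate
Conditions: Ac2O, pyridine, DMAP (cat.), CH2Cl2, rt
Reagents that add atoms: acetic anhydride, CC(=O)OC(C)=O
Why: Standard nucleophile-catalysed acetylation of the only free hydroxyl (O13), with retention at C13.

Step 17
Reactants: 21 (2R,3R,5R,6S,8R)-8-[(1S)-1-acetoxypropyl]-5,6-(isopropylidenedioxy)-2-[(2Z)-pent-2-en-4-yn-1-yl]oxocan-3-yl acetate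
Product: 22 (2R,3R,5R,6S,8R)-8-[(1S)-1-acetoxypropyl]-5,6-dihydroxy-2-[(2Z)-pent-2-en-4-yn-1-yl]oxocan-3-yl acetate (CNP0314743.1)
Conditions: AcOH–H2O (4:1), 40 °C
Reagents that add atoms: none
Why: Mild aqueous acid hydrolysis of the isopropylidene acetal releases the cis-9,10-diol without cleaving the two acetates or affecting the enyne.

**Compound list**

1 | (±)-pent-1-en-3-ol | C=CC(O)CC | starting material
2 | (2R,3S)-1,2-epoxypentan-3-ol | CC[C@H](O)[C@H]1CO1 | intermediate
3 | tert-butyldimethyl{(1S)-1-[(2R)-oxiran-2-yl]propoxy}silane | CC[C@H](O[Si](C)(C)C(C)(C)C)[C@H]1CO1 | intermediate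
4 | cyclopentane-1,3-dione | O=C1CCC(=O)C1 | starting material
5 | 2-[(2R,3S)-3-(tert-butyldimethylsilyloxy)-2-hydroxypentyl]cyclopentane-1,3-dione (not isolated) | O=C1CCC(=O)C1C[C@@H](O)[C@H](CC)O[Si](C)(C)C(C)(C)C | intermediate
6 | (2R)-2-[(1S)-1-(tert-butyldimethylsilyloxy)propyl]-2,3,5,6-tetrahydro-4H-cyclopenta[b]furan-4-one | O=C1CCC2=C1C[C@H]([C@H](CC)O[Si](C)(C)C(C)(C)C)O2 | intermediate
7 | (2R,4R)-2-[(1S)-1-(tert-butyldimethylsilyloxy)propyl]-3,4,5,6-tetrahydro-2H-cyclopenta[b]furan-4-ol | O[C@@H]1CCC2=C1C[C@H]([C@H](CC)O[Si](C)(C)C(C)(C)C)O2 | intermediate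
8 | tert-butyldimethyl{(1S)-1-[(2R,4R)-4-(triethylsilyloxy)-3,4,5,6-tetrahydro-2H-cyclopenta[b]furan-2-yl]propoxy}silane (key-step precursor) | CC[Si](CC)(CC)O[C@@H]1CCC2=C1C[C@H]([C@H](CC)O[Si](C)(C)C(C)(C)C)O2 | intermediate
9 | (5R,8R)-8-[(1S)-1-(tert-butyldimethylsilyloxy)propyl]-6-hydroperoxy-6-methoxy-5-(triethylsilyloxy)oxocan-2-one, both C6 epimers (not isolated) | O=C1CC[C@@H](O[Si](CC)(CC)CC)C(OC)(OO)C[C@H]([C@H](CC)O[Si](C)(C)C(C)(C)C)O1 | intermediate
10 | (5R,8R)-8-[(1S)-1-(tert-butyldimethylsilyloxy)propyl]-5-(triethylsilyloxy)oxocane-2,6-dione (key-step product) | O=C1CC[C@@H](O[Si](CC)(CC)CC)C(=O)C[C@H]([C@H](CC)O[Si](C)(C)C(C)(C)C)O1 | intermediate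
11 | (5R,6S,8R)-8-[(1S)-1-(tert-butyldimethylsilyloxy)propyl]-6-hydroxy-5-(triethylsilyloxy)oxocan-2-one | O=C1CC[C@@H](O[Si](CC)(CC)CC)[C@@H](O)C[C@H]([C@H](CC)O[Si](C)(C)C(C)(C)C)O1 | intermediate
12 | (5R,6S,8R)-8-[(1S)-1-(tert-butyldimethylsilyloxy)propyl]-5,6-(isopropylidenedioxy)oxocan-2-one | O=C1CC[C@H]2OC(C)(C)O[C@H]2C[C@H]([C@H](CC)O[Si](C)(C)C(C)(C)C)O1 | intermediate
13 | (5R,6S,8R)-8-[(1S)-1-(tert-butyldimethylsilyloxy)propyl]-5,6-(isopropylidenedioxy)-5,6,7,8-tetrahydro-4H-oxocin-2-yl diphenyl phosphate | O=P(Oc1ccccc1)(Oc1ccccc1)O/C1=C/C[C@H]2OC(C)(C)O[C@H]2C[C@H]([C@H](CC)O[Si](C)(C)C(C)(C)C)O1 | intermediate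
14 | 2-{[(5R,6S,8R)-8-[(1S)-1-(tert-butyldimethylsilyloxy)propyl]-5,6-(isopropylidenedioxy)-5,6,7,8-tetrahydro-4H-oxocin-2-yl]methyl}-1,3-dioxolane | O1CCOC1C/C3=C/C[C@H]2OC(C)(C)O[C@H]2C[C@H]([C@H](CC)O[Si](C)(C)C(C)(C)C)O3 | intermediate
15 | [(2R,3S,5R,6S,8R)-2-(1,3-dioxolan-2-ylmethyl)-8-[(1S)-1-(tert-butyldimethylsilyloxy)propyl]-5,6-(isopropylidenedioxy)oxocan-3-yl]borane (not isolated) | O1CCOC1C[C@H]3O[C@@H]([C@H](CC)O[Si](C)(C)C(C)(C)C)C[C@@H]2OC(C)(C)O[C@@H]2C[C@@H]3B | intermediate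
16 | (2R,3S,5R,6S,8R)-2-(1,3-dioxolan-2-ylmethyl)-8-[(1S)-1-(tert-butyldimethylsilyloxy)propyl]-5,6-(isopropylidenedioxy)oxocan-3-ol | O1CCOC1C[C@H]3O[C@@H]([C@H](CC)O[Si](C)(C)C(C)(C)C)C[C@@H]2OC(C)(C)O[C@@H]2C[C@@H]3O | intermediate
17 | (2R,3R,5R,6S,8R)-2-(1,3-dioxolan-2-ylmethyl)-8-[(1S)-1-(tert-butyldimethylsilyloxy)propyl]-5,6-(isopropylidenedioxy)oxocan-3-yl acetate | O1CCOC1C[C@H]3O[C@@H]([C@H](CC)O[Si](C)(C)C(C)(C)C)C[C@@H]2OC(C)(C)O[C@@H]2C[C@H]3OC(C)=O | intermediate
18 | (2R,3R,5R,6S,8R)-8-[(1S)-1-(tert-butyldimethylsilyloxy)propyl]-5,6-(isopropylidenedioxy)-2-(2-oxoethyl)oxocan-3-yl acetate | O=CC[C@H]3O[C@@H]([C@H](CC)O[Si](C)(C)C(C)(C)C)C[C@@H]2OC(C)(C)O[C@@H]2C[C@H]3OC(C)=O | intermediate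
19 | (2R,3R,5R,6S,8R)-8-[(1S)-1-(tert-butyldimethylsilyloxy)propyl]-5,6-(isopropylidenedioxy)-2-[(2Z)-5-(triisopropylsilyl)pent-2-en-4-yn-1-yl]oxocan-3-yl acetate | CC(C)[Si](C(C)C)(C(C)C)C#C/C=C\C[C@H]3O[C@@H]([C@H](CC)O[Si](C)(C)C(C)(C)C)C[C@@H]2OC(C)(C)O[C@@H]2C[C@H]3OC(C)=O | intermediate
20 | (2R,3R,5R,6S,8R)-8-[(1S)-1-hydroxypropyl]-5,6-(isopropylidenedioxy)-2-[(2Z)-pent-2-en-4-yn-1-yl]oxocan-3-yl acetate | C#C/C=C\C[C@H]3O[C@@H]([C@H](CC)O)C[C@@H]2OC(C)(C)O[C@@H]2C[C@H]3OC(C)=O | intermediate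
21 | (2R,3R,5R,6S,8R)-8-[(1S)-1-acetoxypropyl]-5,6-(isopropylidenedioxy)-2-[(2Z)-pent-2-en-4-yn-1-yl]oxocan-3-yl acetate | C#C/C=C\C[C@H]3O[C@@H]([C@H](CC)OC(C)=O)C[C@@H]2OC(C)(C)O[C@@H]2C[C@H]3OC(C)=O | intermediate
22 | (2R,3R,5R,6S,8R)-8-[(1S)-1-acetoxypropyl]-5,6-dihydroxy-2-[(2Z)-pent-2-en-4-yn-1-yl]oxocan-3-yl acetate (CNP0314743.1) | C#C/C=C\C[C@H]1O[C@@H]([C@H](CC)OC(C)=O)C[C@H](O)[C@H](O)C[C@H]1OC(C)=O | target

**Totals and risks**

Total step count: 17. Longest linear sequence: 17 steps (1 → 22).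

Steps most likely to fail:

1. Step 3. The dione enolate is a weak nucleophile, so the alkylation may stall or divert into O-alkylation and solvolysis of the epoxide. The fallback sets out from 4 and returns at 6; it makes C10–C11 by condensation and transfer hydrogenation instead of SN2 alkylation, and C12–O by epoxide opening. Purchased (E)-pent-2-en-1-ol (CC/C=C/CO) would be epoxidised under Sharpless conditions with L-(+)-diethyl tartrate to (2S,3S)-2,3-epoxypentan-1-ol F1. Parikh–Doering oxidation (SO3·pyridine, DMSO, i-Pr2NEt) would give (2R,3S)-2,3-epoxypentanal F2. Proline-catalysed Knoevenagel condensation of F2 with 4 in the presence of Hantzsch ester (CH2Cl2, rt) should give 2-{[(2S,3S)-3-ethyloxiran-2-yl]methyl}cyclopentane-1,3-dione F3. Its enol oxygen should open the epoxide at C12 in a 5-exo mode with inversion, giving (2R)-2-[(1S)-1-hydroxypropyl]-2,3,5,6-tetrahydro-4H-cyclopenta[b]furan-4-one F4. Silylation (TBSCl, imidazole, DMF) then gives 6.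

2. Step 4. Hydride transfer to the deactivated vinylogous ester carbonyl may be slow, so that uncatalysed borane reduction erodes the facial selectivity, and the product may ionise at the allylic position during work-up. The fallback sets out from 6 and returns at 8; it relies on separation instead of reagent control. Luche reduction (NaBH4, CeCl3·7H2O, MeOH, −40 °C) would give 7 together with its C9 epimer, (2R,4S)-2-[(1S)-1-(tert-butyldimethylsilyloxy)propyl]-3,4,5,6-tetrahydro-2H-cyclopenta[b]furan-4-ol F5. The mixture would be silylated as in step 5 to 8 and tert-butyldimethyl{(1S)-1-[(2R,4S)-4-(triethylsilyloxy)-3,4,5,6-tetrahydro-2H-cyclopenta[b]furan-2-yl]propoxy}silane F6, which are separated by chromatography on Et3N-deactivated silica. F6 would be recycled by desilylation (Bu4NF) to F5 and MnO2 oxidation back to 6.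

3. Step 12. Displacement at the hindered ring carbinol next to the C6 ether carbon may be outrun by elimination to an unsaturated ether, or may not proceed. The fallback sets out from 16 and returns at 17; it inverts C7 by oxidation and reduction. Dess–Martin periodinane (NaHCO3, CH2Cl2) would give (2R,5R,6S,8R)-2-(1,3-dioxolan-2-ylmethyl)-8-[(1S)-1-(tert-butyldimethylsilyloxy)propyl]-5,6-(isopropylidenedioxy)oxocan-3-one F7. LiBH(s-Bu)3 at −78 °C should deliver hydride anti to the C6 substituent to give (2R,3R,5R,6S,8R)-2-(1,3-dioxolan-2-ylmethyl)-8-[(1S)-1-(tert-butyldimethylsilyloxy)propyl]-5,6-(isopropylidenedioxy)oxocan-3-ol F8. Acetylation (Ac2O, pyridine, DMAP) then gives 17.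

**Further compounds**

F1 | step 3 | (2S,3S)-2,3-epoxypentan-1-ol | CC[C@@H]1O[C@H]1CO
F2 | step 3 | (2R,3S)-2,3-epoxypentanal | CC[C@@H]1O[C@H]1C=O
F3 | step 3 | 2-{[(2S,3S)-3-ethyloxiran-2-yl]methyl}cyclopentane-1,3-dione | O=C1CCC(=O)C1C[C@@H]2O[C@H]2CC
F4 | step 3 | (2R)-2-[(1S)-1-hydroxypropyl]-2,3,5,6-tetrahydro-4H-cyclopenta[b]furan-4-one | O=C1CCC2=C1C[C@H]([C@H](CC)O)O2
F5 | step 4 | (2R,4S)-2-[(1S)-1-(tert-butyldimethylsilyloxy)propyl]-3,4,5,6-tetrahydro-2H-cyclopenta[b]furan-4-ol | O[C@H]1CCC2=C1C[C@H]([C@H](CC)O[Si](C)(C)C(C)(C)C)O2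
F6 | step 4 | tert-butyldimethyl{(1S)-1-[(2R,4S)-4-(triethylsilyloxy)-3,4,5,6-tetrahydro-2H-cyclopenta[b]furan-2-yl]propoxy}silane | CC[Si](CC)(CC)O[C@H]1CCC2=C1C[C@H]([C@H](CC)O[Si](C)(C)C(C)(C)C)O2
F7 | step 12 | (2R,5R,6S,8R)-2-(1,3-dioxolan-2-ylmethyl)-8-[(1S)-1-(tert-butyldimethylsilyloxy)propyl]-5,6-(isopropylidenedioxy)oxocan-3-one | O1CCOC1C[C@H]3O[C@@H]([C@H](CC)O[Si](C)(C)C(C)(C)C)C[C@@H]2OC(C)(C)O[C@@H]2CC3=O
F8 | step 12 | (2R,3R,5R,6S,8R)-2-(1,3-dioxolan-2-ylmethyl)-8-[(1S)-1-(tert-butyldimethylsilyloxy)propyl]-5,6-(isopropylidenedioxy)oxocan-3-ol | O1CCOC1C[C@H]3O[C@@H]([C@H](CC)O[Si](C)(C)C(C)(C)C)C[C@@H]2OC(C)(C)O[C@@H]2C[C@H]3O
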